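At a small charge a substrate molecule seldom meets a partner, so follow one molecule and ask for its chances at each fork.

substrate 37 mM; time 12 d

    2 substrate → homo dimer (k1 = 10 L mol⁻¹ h⁻¹)
    intermediate ⇌ target (K2 = 0.44, k2 = 0.59 h⁻¹)
    substrate + target ⇌ idle adduct, settled at all times (K3 = 12 L mol⁻¹)
    intermediate → side product (k4 = 0.057 h⁻¹)
    substrate ⇌ intermediate (K5 = 0.28, k5 = 0.21 h⁻¹)

- why nothing more happens at 12 d, or that something still does (all of the substrate has reacted / it is still moving / forward and back rates have come level)
- how much side product there is at 12 d, in percent of the substrate charged

- percent here means substrate units held: one idle adduct or homo dimer counts as two
- what is said of target includes idle adduct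
- a doubled species enters its step squared and goes two at a time
- in an amount of target, one idle adduct counts as one target
- the reaction counts as stopped when no species that holds the substrate changes by six tenths of a point or more over the second half of the time
- run time (flask): 12 d

Turn the question round: what must be true for side product to pass homo dimer? Substrate, intermediate and target relax towards balance with half-lives of 0.722 h and 0.359 h. So I treat them as a pre-equilibrium, one pool of concentration P, leaving the idle adduct aside. Then P = g[substrate], where g, the pool held per unit of free substrate, is 1.40. The pool leaks at λ[substrate], where λ, the leak constant, is 0.0160 h⁻¹. It loses substrate to homo dimer at β[substrate] squared, where β, twice the dimerisation constant, is 20.0 L mol⁻¹ h⁻¹. A unit of it therefore leaks with chance P*/(P* + P), where P* = gλ/β = 1.12 mM, the even-fork concentration, at which leak and dimerisation are equally likely. By this reckoning side product takes the larger share at a charge c near or below P*, but yours is 33.0 times larger.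

Summing the chances as the pool falls gives a share of (P*/c)·ln(1 + c/P*) = 10.7%. Balance takes 0.722 h, while the first half-life by dimerisation is 1.35 h. So the first hours fall short of balance, and I expect my figure to run high. Both exits are one-way. At low P the pool's half-life is 2.54 d, and the run holds 4.72 of these, so I expect it used up rather than balanced.

The forecast says "all of the substrate has reacted" and 10%, below my figure, on the ground that “the slow first-order leak to side product, which wins only at low concentration”.

The flask gives "all of the substrate has reacted", with 0.0900% substrate left, and 9.67% side product at 12 d. The forecast stands. The answer moves by 5 points at charges of 20.5 mM and 96.6 mM. My share lies 1 percentage point above the flask's value. The neighbouring flask, charged with 150 mM, stands 134 times above P*. The same reckoning gives it 3.66%, and that flask holds 3.30% side product at 12.0 d.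

The numbers of this flask were chosen freely; the rest is arithmetic.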